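**Larch's clock.** Start from the larch run, your flask's neighbour with 1.8 mM of free catalyst against 1.2 mM and the same charges of substrate and coupling partner.

| setting | oak | birch | larch | flask |
|---|---|---|---|---|
| substrate | 0.025 M | 0.10 M | 0.050 M | 0.050 M |
| coupling partner | 0.050 M | 0.050 M | 0.050 M | 0.0500 M |
| capture agent | 1 mM | 1 mM | 1 mM | 1.00 mM |
| free catalyst | 1.2 mM | 1.2 mM | 1.8 mM | 1.2 mM |
| remark | run made earlier | run made earlier | run made earlier |  |

| run | time / min | target / % |
|---|---|---|
| oak | 0.667 | 23.0 |
| oak | 1.33 | 41.6 |
| oak | 2.50 | 65.5 |
| oak | 4.00 | 84.1 |
| oak | 8.00 | 97.7 |
| birch | 0.667 | 8.8 |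
| birch | 1.33 | 15.5 |
| birch | 2.50 | 26.1 |
| birch | 4.00 | 34.1 |
| birch | 8.00 | 45.1 |
| larch | 0.667 | 21.9 |
| larch | 1.33 | 39.0 |
| larch | 2.50 | 60.2 |
| larch | 4.00 | 76.0 |
| larch | 8.00 | 93.9 |

(scatter of a reading: 0.3 percentage points)

- no earlier run changes the charge of coupling partner; that part of a forecast is a guess

- apparent order in free catalyst when 30% of the substrate are converted (percent change of the rate of making target for one percent more free catalyst charged)
- apparent order in coupling partner when 30% of the substrate are converted (percent change of the rate of making target for one percent more coupling partner charged)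

Its first two readings span 30% conversion and give, as an average over that interval, 12.9 mM min⁻¹ of target. Its charged catalyst over that rate is 0.140 min: the round time, the minutes a charged catalyst needs per target molecule.

**The curve.** Suppose your flask keeps larch's round time at each conversion, not just near 30%. It is then larch on a clock stretched by 1.50. It starts with 21.9% target at 1.00 min, an average opening slope of 10.9 mM min⁻¹. It bends through 60.2% at 3.75 min and 76.0% at 6.00 min, then flattens to 93.9% at 12.0 min. Substrate and coupling partner are charged equally, so neither is in excess, and the curve climbs towards the charge.

**My reckoning.** At 30% conversion the flask should make 8.60 mM min⁻¹. A constant round time means order one in free catalyst, and that is my figure. For coupling partner I commit to none, since no run changes its charge.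

**The forecast.** It gives 1.25 for free catalyst and 0.85 for coupling partner, suggesting that “the capture agent sequesters catalyst”.

**The result.** The flask gives 1.2 and 0.71, making target at 8.49 mM min⁻¹ when 30% of its substrate is converted, after 1.36 min.

    substrate + free catalyst → catalyst intermediate A (k = 13.0 M⁻¹ s⁻¹)
    coupling partner + catalyst intermediate A → catalyst intermediate B (k = 7.80 M⁻¹ s⁻¹)
    catalyst intermediate B → by-product + catalyst intermediate C (k = 10.0 s⁻¹)
    catalyst intermediate C → free catalyst + target (k = 0.850 s⁻¹)
    capture agent + catalyst intermediate C → trapped intermediate (k = 13.0 M⁻¹ s⁻¹)

**The split.** The flask's round time is 0.141 min, close to larch's reading of 0.140 min, yet the order in free catalyst is 1.2, not my one. Capture of catalyst intermediate C is a part of the round time. Run without that step, the same flask makes target 1.20 times as fast at 30% conversion, so its round time there shortens to 0.117 min. In that run the order in free catalyst drops to 1.0.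

The data are simulated with constants of no real substance; the scatter is artificial.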